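The dihydrodioxine ring is cut at the aryl–oxygen bond O1–C8a and at C2–H, not at an alkyl C–O or a C–aryl bond. The precursor is a racemic α-aryloxy deoxybenzoin: C2 is a ketone bearing the catechol ring, C3 bears the resorcinol ring and O4, and O4 sits on a 2-fluoro-5-cyanophenyl ring. Two features of the target are exploited. C3–H becomes freely epimerisable beside a C2 carbonyl. O1 lies para to C6, the styryl carbon, where an acceptor activates SNAr. One pot (dynamic kinetic asymmetric transfer hydrogenation, then fluoride displacement) sets C2 and C3 together, fixes the O1/O4 regiochemistry and closes the ring. The stilbene is attached afterwards.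

Key step: step 6

Remark: atom labels follow 2,3-dihydro-1,4-benzodioxine numbering (O1, C2 with the 3,4-dioxygenated ring, C3 with the 3,5-dioxygenated ring, O4, C6 with the styryl group); the SMILES is read as the trans-(2R,3R) isomer; MOM = methoxymethyl.

Step 1
Reactants: 1 3',4'-dihydroxyacetophenone
Product: 2 1-[3,4-bis(methoxymethoxy)phenyl]ethanone
Conditions: MOMCl (2.5 equiv), iPr2NEt (3 equiv), CH2Cl2, 0 °C to rt
Reagents that add atoms: chloromethyl methyl ether (MOMCl), COCCl
Why: Williamson-type O-alkylation of both phenols with a reactive α-chloro ether; the MOM acetals tolerate the bases, hydrides, fluoride and Pd steps ahead and leave under mild acid.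

Step 2
Reactants: 3 5-bromoresorcinol (5-bromobenzene-1,3-diol)
Product: 4 1-bromo-3,5-bis(methoxymethoxy)benzene
Conditions: MOMCl (2.5 equiv), iPr2NEt (3 equiv), CH2Cl2, 0 °C to rt
Reagents that add atoms: chloromethyl methyl ether (MOMCl), COCCl
Why: The same Williamson-type O-alkylation gives one aryl bromide that serves twice, as the C3 aryl donor in step 3 and as the stilbene terminus in step 9.

Step 3
Reactants: 2 1-[3,4-bis(methoxymethoxy)phenyl]ethanone; 4 1-bromo-3,5-bis(methoxymethoxy)benzene
Product: 5 1-[3,4-bis(methoxymethoxy)phenyl]-2-[3,5-bis(methoxymethoxy)phenyl]ethanone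
Conditions: Pd2(dba)3 (1 mol %), rac-BINAP (2.5 mol %), NaOtBu, THF, 70 °C
Reagents that add atoms: none
Why: Buchwald–Hartwig-type Pd-catalysed α-arylation of a methyl ketone enolate; the chelating ligand and the lower reactivity of the more stabilised product enolate should hold the reaction at monoarylation.

Step 4
Reactants: 5 1-[3,4-bis(methoxymethoxy)phenyl]-2-[3,5-bis(methoxymethoxy)phenyl]ethanone
Product: 7 2-bromo-1-[3,4-bis(methoxymethoxy)phenyl]-2-[3,5-bis(methoxymethoxy)phenyl]ethanone (racemic), via trimethylsilyl enol ether 6 (not isolated)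
Conditions: LiHMDS, TMSCl, THF, −78 to 0 °C; then NBS, −78 °C
Reagents that add atoms: N-bromosuccinimide (NBS), O=C1CCC(=O)N1Br; chlorotrimethylsilane (TMSCl, atoms in 6 only), C[Si](C)(C)Cl
Why: Electrophilic α-bromination of a silyl enol ether, which at −78 °C is far more nucleophilic than the dialkoxyarene rings, runs acid-free and spares the MOM groups; the new stereocentre is racemic, which is all that step 6 needs.

Step 5
Reactants: 7 2-bromo-1-[3,4-bis(methoxymethoxy)phenyl]-2-[3,5-bis(methoxymethoxy)phenyl]ethanone (racemic); 8 4-fluoro-3-hydroxybenzonitrile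
Product: 9 3-{2-[3,4-bis(methoxymethoxy)phenyl]-1-[3,5-bis(methoxymethoxy)phenyl]-2-oxoethoxy}-4-fluorobenzonitrile (racemic)
Conditions: K2CO3, acetone, 0 °C to rt, Ar
Reagents that add atoms: none
Why: Williamson SN2 etherification of an acidic phenol with a doubly activated (benzylic, α-keto) bromide proceeds at or below rt, where the product enolate does not yet attack the aryl fluoride; it places O4 on C3, and the stereocentre stays racemic and labile.

Step 6
Reactants: 9 3-{2-[3,4-bis(methoxymethoxy)phenyl]-1-[3,5-bis(methoxymethoxy)phenyl]-2-oxoethoxy}-4-fluorobenzonitrile (racemic)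
Product: 11 (2R,3R)-2-[3,4-bis(methoxymethoxy)phenyl]-3-[3,5-bis(methoxymethoxy)phenyl]-2,3-dihydro-1,4-benzodioxine-6-carbonitrile, via syn-(1R,2R)-fluoro alcohol 10 (not isolated)
Conditions: RuCl[(S,S)-TsDPEN](p-cymene) (2 mol %), HCO2H/Et3N (5:2), DMF, 40 °C; then Cs2CO3 (excess), 70 °C
Reagents that add atoms: none
Why: The step is a Noyori–Ikariya asymmetric transfer hydrogenation run as a dynamic kinetic resolution, the reaction type by which the same (S,S)-catalyst takes racemic benzoin to (R,R)-hydrobenzoin, followed in the same flask by an intramolecular SNAr etherification. C3–H of 9 is flanked by the C2 carbonyl, the resorcinol ring and an electron-poor aryloxy group, so that Et3N should racemise it through the enol faster than the hindered, electron-rich ketone is reduced, and both enantiomers drain through the faster-reacting one. C2 is set by the catalyst, whose concerted Ru–H/N–H transfer holds the C2 aryl ring against the η6-cymene (CH/π contact) and delivers hydride to the face that gives (R)-C2, while C3 is set by matching, because only (R)-9 can offer that face in a Felkin–Anh conformer (C3–O4 anti to the incoming hydride, C3–H beside its trajectory), which leads to the syn-(1R,2R)-alcohol 10. Once the ketone is consumed, Cs2CO3 generates the C2 alkoxide, which adds to the C–F carbon para to the nitrile (Meisenheimer adduct, 6-exo-trig) and expels fluoride, so that the O1–C8a bond closes the six-membered ring without breaking a bond at C2 or C3 and syn-10 maps onto the trans-(2R,3R) ring with both aryl groups equatorial. The selectivities needed are syn over anti, which rests on the matched catalyst/Felkin–Anh pair, and O1 versus O4 regiochemistry, which is built into 9 because O4 is already in place, only the fluorine-bearing carbon is activated by the para nitrile, and ipso attack (Smiles shift) at the carbon meta to the nitrile is not. The base is held back until reduction is complete because the enolate of 9 would otherwise displace fluoride through its oxygen and erase both stereocentres.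

Step 7
Reactants: 11 (2R,3R)-2-[3,4-bis(methoxymethoxy)phenyl]-3-[3,5-bis(methoxymethoxy)phenyl]-2,3-dihydro-1,4-benzodioxine-6-carbonitrile
Product: 13 (2R,3R)-2-[3,4-bis(methoxymethoxy)phenyl]-3-[3,5-bis(methoxymethoxy)phenyl]-2,3-dihydro-1,4-benzodioxine-6-carbaldehyde, via N-aluminated aldimine 12 (not isolated)
Conditions: DIBAL-H (1.5 equiv), toluene, −78 °C; then 10 % aq. citric acid, 0 °C
Reagents that add atoms: water, O; diisobutylaluminium hydride (DIBAL-H, atoms in 12 only), CC(C)C[AlH]CC(C)C
Why: Partial reduction of an aryl nitrile with DIBAL-H stops at the N-aluminated aldimine, which hydrolyses on mildly acidic work-up; the aryl MOM ethers and the two benzylic ether stereocentres are inert at −78 °C.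

Step 8
Reactants: 13 (2R,3R)-2-[3,4-bis(methoxymethoxy)phenyl]-3-[3,5-bis(methoxymethoxy)phenyl]-2,3-dihydro-1,4-benzodioxine-6-carbaldehyde
Product: 14 (2R,3R)-2-[3,4-bis(methoxymethoxy)phenyl]-3-[3,5-bis(methoxymethoxy)phenyl]-6-ethenyl-2,3-dihydro-1,4-benzodioxine
Conditions: Ph3PCH3Br, KOtBu, THF, 0 °C to rt
Reagents that add atoms: methyltriphenylphosphonium bromide, C[P+](c1ccccc1)(c1ccccc1)c1ccccc1.[Br-]
Why: Wittig methylenation with a non-stabilised ylide; C2–H and C3–H are not acidic enough to be touched, so the configuration is retained.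

Step 9
Reactants: 14 (2R,3R)-2-[3,4-bis(methoxymethoxy)phenyl]-3-[3,5-bis(methoxymethoxy)phenyl]-6-ethenyl-2,3-dihydro-1,4-benzodioxine; 4 1-bromo-3,5-bis(methoxymethoxy)benzene
Product: 15 (2R,3R)-2-[3,4-bis(methoxymethoxy)phenyl]-3-[3,5-bis(methoxymethoxy)phenyl]-6-{(E)-2-[3,5-bis(methoxymethoxy)phenyl]ethenyl}-2,3-dihydro-1,4-benzodioxine (hexakis-MOM ether of maackin)
Conditions: Pd(OAc)2 (5 mol %), P(o-tol)3 (12 mol %), Et3N, DMF, 100 °C
Reagents that add atoms: none
Why: Mizoroki–Heck arylation of a terminal styrene takes place at the unsubstituted carbon, and syn insertion followed by syn β-hydride elimination should give the E-stilbene.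

Step 10
Reactants: 15 hexakis-MOM ether of maackin
Product: 16 maackin, 4-{(2R,3R)-3-(3,5-dihydroxyphenyl)-6-[(E)-2-(3,5-dihydroxyphenyl)ethenyl]-2,3-dihydro-1,4-benzodioxin-2-yl}benzene-1,2-diol
Conditions: HCl (1.25 M in MeOH), THF, 40 °C, Ar
Reagents that add atoms: none
Why: Acid-catalysed transacetalisation transfers the six MOM groups to methanol; C3 (meta-oxygenated ring) has no pathway for epimerisation, and any reversible ionisation of C2–O1 recloses to the more stable trans-diequatorial ring, so the configuration should hold.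

Compound list
1 | 3',4'-dihydroxyacetophenone | CC(=O)c1ccc(O)c(O)c1 | starting material
2 | 1-[3,4-bis(methoxymethoxy)phenyl]ethanone | CC(=O)c1ccc(OCOC)c(OCOC)c1 | intermediate
3 | 5-bromoresorcinol | Oc1cc(O)cc(Br)c1 | starting material
4 | 1-bromo-3,5-bis(methoxymethoxy)benzene | COCOc1cc(Br)cc(OCOC)c1 | intermediate
5 | 1-[3,4-bis(methoxymethoxy)phenyl]-2-[3,5-bis(methoxymethoxy)phenyl]ethanone | COCOc1cc(CC(=O)c2ccc(OCOC)c(OCOC)c2)cc(OCOC)c1 | intermediate
6 | (Z)-trimethylsilyl enol ether of 5 (geometry of no consequence) | COCOc1cc(/C=C(\O[Si](C)(C)C)c2ccc(OCOC)c(OCOC)c2)cc(OCOC)c1 | intermediate (not isolated)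
7 | 2-bromo-1-[3,4-bis(methoxymethoxy)phenyl]-2-[3,5-bis(methoxymethoxy)phenyl]ethanone, racemic | COCOc1cc(C(Br)C(=O)c2ccc(OCOC)c(OCOC)c2)cc(OCOC)c1 | intermediate
8 | 4-fluoro-3-hydroxybenzonitrile | N#Cc1ccc(F)c(O)c1 | starting material
9 | 3-{2-[3,4-bis(methoxymethoxy)phenyl]-1-[3,5-bis(methoxymethoxy)phenyl]-2-oxoethoxy}-4-fluorobenzonitrile, racemic | COCOc1cc(C(Oc2cc(C#N)ccc2F)C(=O)c2ccc(OCOC)c(OCOC)c2)cc(OCOC)c1 | intermediate
10 | 3-{(1R,2R)-2-[3,4-bis(methoxymethoxy)phenyl]-1-[3,5-bis(methoxymethoxy)phenyl]-2-hydroxyethoxy}-4-fluorobenzonitrile | O[C@H](c1ccc(OCOC)c(OCOC)c1)[C@@H](c1cc(OCOC)cc(OCOC)c1)Oc1cc(C#N)ccc1F | intermediate (not isolated)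
11 | (2R,3R)-2-[3,4-bis(methoxymethoxy)phenyl]-3-[3,5-bis(methoxymethoxy)phenyl]-2,3-dihydro-1,4-benzodioxine-6-carbonitrile | N#Cc1ccc2c(c1)O[C@H](c1cc(OCOC)cc(OCOC)c1)[C@@H](c1ccc(OCOC)c(OCOC)c1)O2 | intermediate
12 | N-(diisobutylaluminio)aldimine of 13 | CC(C)C[Al](CC(C)C)N=Cc1ccc2c(c1)O[C@H](c1cc(OCOC)cc(OCOC)c1)[C@@H](c1ccc(OCOC)c(OCOC)c1)O2 | intermediate (not isolated)
13 | (2R,3R)-2-[3,4-bis(methoxymethoxy)phenyl]-3-[3,5-bis(methoxymethoxy)phenyl]-2,3-dihydro-1,4-benzodioxine-6-carbaldehyde | O=Cc1ccc2c(c1)O[C@H](c1cc(OCOC)cc(OCOC)c1)[C@@H](c1ccc(OCOC)c(OCOC)c1)O2 | intermediate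
14 | (2R,3R)-2-[3,4-bis(methoxymethoxy)phenyl]-3-[3,5-bis(methoxymethoxy)phenyl]-6-ethenyl-2,3-dihydro-1,4-benzodioxine | C=Cc1ccc2c(c1)O[C@H](c1cc(OCOC)cc(OCOC)c1)[C@@H](c1ccc(OCOC)c(OCOC)c1)O2 | intermediate
15 | hexakis-MOM ether of maackin | COCOc1cc(OCOC)cc(/C=C/c2ccc3c(c2)O[C@H](c2cc(OCOC)cc(OCOC)c2)[C@@H](c2ccc(OCOC)c(OCOC)c2)O3)c1 | intermediate
16 | maackin | Oc1cc(O)cc(/C=C/c2ccc3c(c2)O[C@H](c2cc(O)cc(O)c2)[C@@H](c2ccc(O)c(O)c2)O3)c1 | target

Total step count: 10. Longest linear sequence: 9 steps (1 → 2 → 5 → 7 → 9 → 11 → 13 → 14 → 15 → 16).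

Steps most likely to fail

Step 6. The catalyst may discriminate poorly between the two interconverting ketone enantiomers, which would lower the syn/anti selectivity. Enolisation may also fail to keep pace with reduction, so that the resolution is no longer dynamic. The fallback sets out from 9 and comes back at 11. It replaces the dynamic resolution by substrate control plus a classical kinetic resolution. L-Selectride in THF at −78 °C should reduce 9 under Felkin–Anh control to the racemic syn alcohol F1. An acylative kinetic resolution follows (benzotetramisole, isobutyric anhydride, iPr2NEt, CHCl3, 0 °C). The catalyst enantiomer is chosen so that the (1S,2S)-alcohol is converted into its isobutyrate F2 while the (1R,2R)-alcohol 10 stays unreacted. After chromatographic separation, isolated 10 is closed with Cs2CO3 in DMF at 70 °C to 11.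

Step 4. Electrophilic bromination of the very electron-rich 3,5-dialkoxyphenyl ring may compete with attack on the enol ether, or a second α-bromination may occur. The fallback sets out from 5 and comes back at 9, and it uses no halogen electrophile and no basic alkylation. Regitz diazo transfer (p-acetamidobenzenesulfonyl azide, DBU, MeCN, 0 °C to rt) gives the α-diazo ketone F3. Slow addition of F3 to phenol 8 and Rh2(OAc)4 in CH2Cl2 at rt should give 9 by carbenoid O–H insertion.

Step 10. The electron-rich stilbene may oligomerise under acid, and cleavage of the six acetals may stay incomplete at the acid strength the molecule tolerates. The fallback sets out from 13 and 3 and comes back at 16. The acetals are removed before the stilbene exists, and the endgame is run on silyl ethers.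
- Methanolic HCl followed by aqueous work-up converts 13 into the tetraphenol aldehyde F4.
- TBSCl and imidazole in DMF give the tetrakis(TBS) aldehyde F5.
- Wittig methylenation under the conditions of step 8 gives the tetrakis(TBS) styrene F6.
- Compound 3 is silylated in the same way to 1-bromo-3,5-bis(tert-butyldimethylsilyloxy)benzene F7.
- Heck coupling of F6 and F7 under the conditions of step 9 gives the hexakis(TBS) ether of maackin F8.
- Et3N·3HF in THF at rt releases 16.

Further compounds
F1 | step 6 | 3-{(1R*,2R*)-2-[3,4-bis(methoxymethoxy)phenyl]-1-[3,5-bis(methoxymethoxy)phenyl]-2-hydroxyethoxy}-4-fluorobenzonitrile, racemic syn alcohol | OC(c1ccc(OCOC)c(OCOC)c1)C(c1cc(OCOC)cc(OCOC)c1)Oc1cc(C#N)ccc1F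
F2 | step 6 | (1S,2S)-1-[3,4-bis(methoxymethoxy)phenyl]-2-[3,5-bis(methoxymethoxy)phenyl]-2-(5-cyano-2-fluorophenoxy)ethyl isobutyrate | CC(C)C(=O)O[C@@H](c1ccc(OCOC)c(OCOC)c1)[C@H](c1cc(OCOC)cc(OCOC)c1)Oc1cc(C#N)ccc1F
F3 | step 4 | 2-diazo-1-[3,4-bis(methoxymethoxy)phenyl]-2-[3,5-bis(methoxymethoxy)phenyl]ethanone | COCOc1cc(C(=[N+]=[N-])C(=O)c2ccc(OCOC)c(OCOC)c2)cc(OCOC)c1
F4 | step 10 | (2R,3R)-2-(3,4-dihydroxyphenyl)-3-(3,5-dihydroxyphenyl)-2,3-dihydro-1,4-benzodioxine-6-carbaldehyde | O=Cc1ccc2c(c1)O[C@H](c1cc(O)cc(O)c1)[C@@H](c1ccc(O)c(O)c1)O2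
F5 | step 10 | tetrakis(tert-butyldimethylsilyl) ether of F4 | O=Cc1ccc2c(c1)O[C@H](c1cc(O[Si](C)(C)C(C)(C)C)cc(O[Si](C)(C)C(C)(C)C)c1)[C@@H](c1ccc(O[Si](C)(C)C(C)(C)C)c(O[Si](C)(C)C(C)(C)C)c1)O2
F6 | step 10 | (2R,3R)-2-[3,4-bis(TBSO)phenyl]-3-[3,5-bis(TBSO)phenyl]-6-ethenyl-2,3-dihydro-1,4-benzodioxine | C=Cc1ccc2c(c1)O[C@H](c1cc(O[Si](C)(C)C(C)(C)C)cc(O[Si](C)(C)C(C)(C)C)c1)[C@@H](c1ccc(O[Si](C)(C)C(C)(C)C)c(O[Si](C)(C)C(C)(C)C)c1)O2
F7 | step 10 | 1-bromo-3,5-bis(tert-butyldimethylsilyloxy)benzene | CC(C)(C)[Si](C)(C)Oc1cc(Br)cc(O[Si](C)(C)C(C)(C)C)c1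
F8 | step 10 | hexakis(tert-butyldimethylsilyl) ether of maackin | CC(C)(C)[Si](C)(C)Oc1cc(O[Si](C)(C)C(C)(C)C)cc(/C=C/c2ccc3c(c2)O[C@H](c2cc(O[Si](C)(C)C(C)(C)C)cc(O[Si](C)(C)C(C)(C)C)c2)[C@@H](c2ccc(O[Si](C)(C)C(C)(C)C)c(O[Si](C)(C)C(C)(C)C)c2)O3)c1
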